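**Strategy.** Everything rests on disconnecting the C4–C4a bond of the 2H-pyran ring and re-attaching C4 to C8a. This turns the chromenol into a spiro-fused 2,5-dihydrofuran/cyclohexa-2,5-dienone. The feature exploited is the para relationship between O1 (on C8a) and the C6 oxygen of the benzene ring, the signature of a p-quinol ether. In the key step an acylative dienone–phenol rearrangement moves vinylic C4 from the spiro carbon to the adjacent CH. The five-membered O-heterocycle grows to the pyran, the carbocycle aromatises, and O6 emerges as its acetate, while all four bonds at C2 stay intact. Both stereocentres derive from one building block, (S)-dehydrolinalool.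

Key step: step 7

Remark on the chemistry: read from the SMILES, the target is (S) at chromene C2 and (S) at the side-chain carbinol C8'. Both centres have the same spatial arrangement of O, unsaturated carbon, CH2 and CH3. Compound 9 is also stereogenic at its spiro carbon. It is carried as a mixture of spiro epimers (SMILES left undefined there) because step 7 erases that centre. The alkene geometry of transient 4 is left undefined.

**Step 1**
Reactants: 1 geraniol
Product: 2 (2S,3S)-2,3-epoxygeraniol
Conditions: Ti(OiPr)4 (5 mol %), L-(+)-DET (6 mol %), anhydrous t-BuOOH (1.5 equiv), 4 Å MS, CH2Cl2, −20 °C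
Reagents that add atoms: tert-butyl hydroperoxide, CC(C)(C)OO
Why: Sharpless asymmetric epoxidation touches only the allylic-alcohol alkene, and with L-(+)-tartrate oxygen is delivered to the face that makes C3 (S), the source of both stereocentres of the target.

**Step 2**
Reactants: 2 (2S,3S)-2,3-epoxygeraniol
Product: 3 (2S,3R)-3-(chloromethyl)-2-methyl-2-(4-methylpent-3-en-1-yl)oxirane (epoxygeranyl chloride)
Conditions: PPh3 (1.3 equiv), CCl4, trace NaHCO3, reflux
Reagents that add atoms: carbon tetrachloride, ClC(Cl)(Cl)Cl
Why: The Appel reaction exchanges the primary OH for Cl by SN2 at C1 under neutral conditions, so the epoxide and both of its centres are untouched (the descriptor at the CH carbon changes only through CIP priority).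

**Step 3**
Reactants: 3 epoxygeranyl chloride
Product: 5 (S)-dehydrolinalool [(3S)-3,7-dimethyloct-6-en-1-yn-3-ol], via chlorovinyl carbinol 4 (not isolated)
Conditions: n-BuLi (3.3 equiv), THF, −78 → −30 °C; H2O
Reagents that add atoms: none
Why: In this base-induced double elimination of a 2,3-epoxy chloride, deprotonation at CHCl opens the epoxide at C2–O to the chlorovinyl alkoxide and a second equivalent removes HCl to give the alkyne, while the C3–O bond is never broken so C3 stays (S).

**Step 4**
Reactants: 5 (S)-dehydrolinalool; 6 4-iodo-3-methylphenol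
Product: 7 4-[(3S)-3-hydroxy-3,7-dimethyloct-6-en-1-yn-1-yl]-3-methylphenol
Conditions: PdCl2(PPh3)2 (2 mol %), CuI (4 mol %), Et3N, THF, degassed, rt
Reagents that add atoms: none
Why: Sonogashira coupling of an aryl iodide with a terminal alkyne tolerates the free phenol and the tertiary alcohol and does not touch the stereocentre.

**Step 5**
Reactants: 7 aryl alkynyl carbinol
Product: 8 4-[(1Z,3S)-3-hydroxy-3,7-dimethylocta-1,6-dien-1-yl]-3-methylphenol
Conditions: H2 (1 atm), Lindlar catalyst, quinoline, EtOAc, rt, stopped after 1 equiv H2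
Reagents that add atoms: none
Why: Lindlar semihydrogenation adds H2 syn to the alkyne to give the Z-styrene, and the trisubstituted alkene is far slower on the poisoned catalyst.

**Step 6**
Reactants: 8 Z-styrenyl carbinol phenol
Product: 9 (2S)-2,6-dimethyl-2-(4-methylpent-3-en-1-yl)-1-oxaspiro[4.5]deca-3,6,9-trien-8-one (both C5 epimers)
Conditions: PhI(OAc)2 (1.1 equiv), MeCN, dilute, 0 °C
Reagents that add atoms: none
Why: In this hypervalent-iodine oxidative dearomatisation (spiroetherification of a 4-substituted phenol), the ortho-methyl group and the Z-geometry twist the alkene out of the arene plane and hold the tertiary OH over the para carbon, so 5-exo capture by oxygen should outrun vinylogous or external capture, the C2–O bond is not broken, and the new spiro centre is inconsequential.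

**Step 7**
Reactants: 9 spiro dihydrofuran dienone
Product: 10 (S)-2,8-dimethyl-2-(4-methylpent-3-en-1-yl)-2H-chromen-6-yl acetate
Conditions: Ac2O (5 equiv), TMSOTf (10 mol %), CH2Cl2, −40 → 0 °C, dark; pyridine quench
Reagents that add atoms: acetic anhydride, CC(=O)OC(C)=O
Why: TMSOTf/Ac2O acetylates the dienone oxygen to a 4-acetoxycyclohexadienyl cation, the C4–C5 σ bond (held parallel to the empty p orbitals by the spiro geometry) carries vinylic C4 from C5 to C10, and the O1-stabilised arenium ion loses H-10 to give the aryl acetate. The closest known reaction type is the dienone–phenol rearrangement of spirodienones in acetic anhydride/acid, including the conversion of 1-oxaspiro[4.5]deca-6,9-dien-8-ones into chroman-6-ols. The 2H-pyran is not closed from a chain but made by a suprafacial 1,2-shift that inserts ring carbon C10 (later C4a) between C4 and C5 (later C8a), a one-atom enlargement of the 2,5-dihydrofuran. No stereocentre is created: the spiro centre is erased, so both epimers of 9 converge, and C2 stays (S) because none of its bonds takes part. Carbon rather than oxygen should migrate because only the carbon shift leaves an oxocarbenium ion and an sp2 carbon migrates well, and C10–H is preferred over C6–Me because only that arenium ion can lose a proton, whereas the C6 adduct is a reversible dead end from which the tethered vinyl group cannot move on. Catalytic acid, low temperature and the absence of any free OH in 9 should spare the trisubstituted alkene and the tertiary allylic C2–O1 bond.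

**Step 8**
Reactants: 10 chromenyl acetate
Product: 11 (S)-2-[(3E)-5-hydroxy-4-methylpent-3-en-1-yl]-2,8-dimethyl-2H-chromen-6-yl acetate
Conditions: SeO2 (0.3 equiv), t-BuOOH (2.5 equiv), CH2Cl2, 0 °C → rt
Reagents that add atoms: selenium dioxide (catalytic oxygen carrier), O=[Se]=O; tert-butyl hydroperoxide (terminal oxygen source), CC(C)(C)OO
Why: Riley-type allylic oxidation (ene reaction, then [2,3]-sigmatropic shift) hydroxylates the E-methyl group of a gem-dimethyl trisubstituted alkene selectively, and the chromene C3=C4 bond has no allylic hydrogen to offer.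

**Step 9**
Reactants: 11 allylic alcohol
Product: 12 (S)-2-[(3E)-5-bromo-4-methylpent-3-en-1-yl]-2,8-dimethyl-2H-chromen-6-yl acetate
Conditions: CBr4 (1.2 equiv), PPh3 (1.3 equiv), CH2Cl2, 0 °C
Reagents that add atoms: carbon tetrabromide, BrC(Br)(Br)Br
Why: Appel bromination converts the primary allylic alcohol by direct SN2 under neutral conditions, keeping the E-alkene, the acetate and the chromene.

**Step 10**
Reactants: 12 allylic bromide; 5 (S)-dehydrolinalool
Product: 13 (S)-2-[(3E,8S)-8-hydroxy-4,8,12-trimethyltrideca-3,11-dien-6-yn-1-yl]-2,8-dimethyl-2H-chromen-6-yl acetate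
Conditions: CuI (20 mol %), n-Bu4NBr (20 mol %), anhydrous K2CO3 (1.5 equiv), DMF, rt
Reagents that add atoms: none
Why: Copper(I)-catalysed allylation of a terminal alkyne should join the halves at the unhindered CH2 with retention of the E-alkene and tolerates the free tertiary alcohol, and because both halves stem from the same enantioenriched 5 the mismatched combinations become separable diastereomers.

**Step 11**
Reactants: 13 enyne acetate
Product: 15 target, (S)-2-[(3E,6E,8S)-8-hydroxy-4,8,12-trimethyltrideca-3,6,11-trien-1-yl]-2,8-dimethyl-2H-chromen-6-ol, via deacetylated enyne 14 (not isolated)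
Conditions: LiAlH4 (4 equiv), THF, 0 → 50 °C, dark; Rochelle salt work-up
Reagents that add atoms: none
Why: Alkoxide-directed trans-hydroalumination of the propargylic alcohol followed by protonolysis gives the E-allylic alcohol while isolated and styrenyl alkenes are inert, and the same hydride first cleaves the aryl acetate, so reduction and deprotection coincide without touching a stereocentre.

**Compound list**
1 | geraniol | CC(C)=CCC/C(C)=C/CO | starting material
2 | (2S,3S)-2,3-epoxygeraniol | CC(C)=CCC[C@]1(C)O[C@H]1CO | intermediate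
3 | (2S,3R)-3-(chloromethyl)-2-methyl-2-(4-methylpent-3-en-1-yl)oxirane | CC(C)=CCC[C@]1(C)O[C@H]1CCl | intermediate
4 | (3S)-1-chloro-3,7-dimethylocta-1,6-dien-3-ol (present as lithium alkoxide, not isolated) | CC(C)=CCC[C@](C)(O)C=CCl | intermediate
5 | (S)-dehydrolinalool, (3S)-3,7-dimethyloct-6-en-1-yn-3-ol | CC(C)=CCC[C@](C)(O)C#C | intermediate
6 | 4-iodo-3-methylphenol | Cc1cc(O)ccc1I | starting material
7 | 4-[(3S)-3-hydroxy-3,7-dimethyloct-6-en-1-yn-1-yl]-3-methylphenol | CC(C)=CCC[C@](C)(O)C#Cc1ccc(O)cc1C | intermediate
8 | 4-[(1Z,3S)-3-hydroxy-3,7-dimethylocta-1,6-dien-1-yl]-3-methylphenol | CC(C)=CCC[C@](C)(O)/C=C\c1ccc(O)cc1C | intermediate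
9 | (2S)-2,6-dimethyl-2-(4-methylpent-3-en-1-yl)-1-oxaspiro[4.5]deca-3,6,9-trien-8-one (C5 epimers) | CC(C)=CCC[C@@]1(C)C=CC2(O1)C=CC(=O)C=C2C | intermediate
10 | (S)-2,8-dimethyl-2-(4-methylpent-3-en-1-yl)-2H-chromen-6-yl acetate | CC(C)=CCC[C@@]1(C)C=Cc2cc(OC(C)=O)cc(C)c2O1 | intermediate
11 | (S)-2-[(3E)-5-hydroxy-4-methylpent-3-en-1-yl]-2,8-dimethyl-2H-chromen-6-yl acetate | OC/C(C)=C/CC[C@@]1(C)C=Cc2cc(OC(C)=O)cc(C)c2O1 | intermediate
12 | (S)-2-[(3E)-5-bromo-4-methylpent-3-en-1-yl]-2,8-dimethyl-2H-chromen-6-yl acetate | BrC/C(C)=C/CC[C@@]1(C)C=Cc2cc(OC(C)=O)cc(C)c2O1 | intermediate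
13 | (S)-2-[(3E,8S)-8-hydroxy-4,8,12-trimethyltrideca-3,11-dien-6-yn-1-yl]-2,8-dimethyl-2H-chromen-6-yl acetate | CC(C)=CCC[C@](C)(O)C#CC/C(C)=C/CC[C@@]1(C)C=Cc2cc(OC(C)=O)cc(C)c2O1 | intermediate
14 | (S)-2-[(3E,8S)-8-hydroxy-4,8,12-trimethyltrideca-3,11-dien-6-yn-1-yl]-2,8-dimethyl-2H-chromen-6-ol (present as aluminate, not isolated) | CC(C)=CCC[C@](C)(O)C#CC/C(C)=C/CC[C@@]1(C)C=Cc2cc(O)cc(C)c2O1 | intermediate
15 | (S)-2-[(3E,6E,8S)-8-hydroxy-4,8,12-trimethyltrideca-3,6,11-trien-1-yl]-2,8-dimethyl-2H-chromen-6-ol | CC(C)=CCC[C@](C)(O)/C=C/C/C(C)=C/CC[C@@]1(C)C=Cc2cc(O)cc(C)c2O1 | target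

**Total step count:** 11. **Longest linear sequence:** 11 steps (1 → 15). Compound 5 from step 3 is used twice, in steps 4 and 10.

**Steps most likely to fail**

**Step 7.**
- The acid strength needed to activate a dienone may cause three problems. The vinyl group may migrate towards the methyl-bearing carbon, followed by methyl wandering. The tertiary allylic C–O bond may ionise, with erosion of enantiopurity. The side-chain alkene may be attacked.
- The fallback sets out from 9 and returns at 10. It lowers the oxidation level so that the same ring-enlarging shift runs under trace acid.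
- DIBAL-H (CH2Cl2, −78 °C) should give the bis-allylic spiro dienol F1.
- Catalytic PPTS (CH2Cl2, 0 °C) should trigger a dienol–benzene rearrangement with the same vinyl shift, giving the 6-deoxychromene F2.
- Iridium-catalysed C–H borylation ([Ir(OMe)(cod)]2, dtbpy, B2pin2, THF, 60 °C) should address C6, the only arene position with two CH neighbours, giving the boronate F3.
- NaBO3 oxidation should give the free chromenol F4, and Ac2O/pyridine leads to 10.

**Step 6.**
- The delocalised phenoxenium ion may be captured at the vinylogous carbon or by acetate. The vinylogous p-hydroxybenzylic tertiary alcohol may also lose water before oxidation.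
- The fallback sets out from 8 and returns at 10. It removes the conjugated double bond from the tether and reinstalls it last.
- Diimide (2-nitrobenzenesulfonyl hydrazide, Et3N, rt) should reduce only the disubstituted alkene, giving the saturated phenol F5.
- PhI(OAc)2 in MeCN should then give the spiro tetrahydrofuran dienone F6, the best-documented substrate class for this spiroetherification.
- Ac2O/acid should enlarge the ring by an alkyl shift to the chromanyl acetate F7.
- DDQ in refluxing dioxane should dehydrogenate C3–C4 to give 10.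

**Step 11.**
- Hydroalumination at the hindered tertiary alkoxide may be sluggish. Prolonged exposure to the basic aluminate may then shift the skipped enyne into conjugation or cause over-reduction.
- The fallback sets out from 5 and 12 and returns at 15. It forms the E-alkene before the union, so steps 10 and 11 are bypassed.
- Pd-catalysed hydrostannation of 5 (Bu3SnH, PdCl2(PPh3)2, THF) should give the distal (E)-vinylstannane F8.
- Stille allylation with 12 (Pd2(dba)3, AsPh3, NMP) should give the target acetate F9.
- K2CO3/MeOH should release 15.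

**Further compounds**
F1 | step 7 | (2S)-2,6-dimethyl-2-(4-methylpent-3-en-1-yl)-1-oxaspiro[4.5]deca-3,6,9-trien-8-ol (C5/C8 isomers) | CC(C)=CCC[C@@]1(C)C=CC2(O1)C=CC(O)C=C2C
F2 | step 7 | (S)-2,8-dimethyl-2-(4-methylpent-3-en-1-yl)-2H-chromene | CC(C)=CCC[C@@]1(C)C=Cc2cccc(C)c2O1
F3 | step 7 | (S)-2,8-dimethyl-2-(4-methylpent-3-en-1-yl)-6-(4,4,5,5-tetramethyl-1,3,2-dioxaborolan-2-yl)-2H-chromene | CC(C)=CCC[C@@]1(C)C=Cc2cc(B3OC(C)(C)C(C)(C)O3)cc(C)c2O1
F4 | step 7 | (S)-2,8-dimethyl-2-(4-methylpent-3-en-1-yl)-2H-chromen-6-ol | CC(C)=CCC[C@@]1(C)C=Cc2cc(O)cc(C)c2O1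
F5 | step 6 | 4-[(3S)-3-hydroxy-3,7-dimethyloct-6-en-1-yl]-3-methylphenol | CC(C)=CCC[C@](C)(O)CCc1ccc(O)cc1C
F6 | step 6 | (2S)-2,6-dimethyl-2-(4-methylpent-3-en-1-yl)-1-oxaspiro[4.5]deca-6,9-dien-8-one (C5 epimers) | CC(C)=CCC[C@@]1(C)CCC2(O1)C=CC(=O)C=C2C
F7 | step 6 | (S)-2,8-dimethyl-2-(4-methylpent-3-en-1-yl)chroman-6-yl acetate | CC(C)=CCC[C@@]1(C)CCc2cc(OC(C)=O)cc(C)c2O1
F8 | step 11 | (1E,3S)-3,7-dimethyl-1-(tributylstannyl)octa-1,6-dien-3-ol | CC(C)=CCC[C@](C)(O)/C=C/[Sn](CCCC)(CCCC)CCCC
F9 | step 11 | (S)-2-[(3E,6E,8S)-8-hydroxy-4,8,12-trimethyltrideca-3,6,11-trien-1-yl]-2,8-dimethyl-2H-chromen-6-yl acetate | CC(C)=CCC[C@](C)(O)/C=C/C/C(C)=C/CC[C@@]1(C)C=Cc2cc(OC(C)=O)cc(C)c2O1
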